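Each millimolar of substrate lost ends as target (crystals counted) or as isomer of the product, so the share asked for is a tally of forks.

in all of them: substrate 31 mM; gas 1.1 mM (held); time 4.0 h
- alder: temperature 60 °C
- birch: temperature 0 °C
- oak: temperature 30 °C
- larch: at 60 °C until 3.0 h, from then on at 0 °C

- the flask that comes out highest in share of target in all that became target or isomer of the product, or "all alike" when all lie within 1.5 percentage points (alder / birch / oak / larch / all alike)
- share of target in all that became target or isomer of the product, alder
- share of target in all that became target or isomer of the product, birch
- share of target in all that became target or isomer of the product, oak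
- share of target in all that became target or isomer of the product, larch

- amounts and yields of target count crystals too
- given per volume of solution although it is solid: crystals
- at the start none of reagent is dissolved
- all constants are for 0 °C and move with temperature by the activation energies and enthalpies

    reagent + tautomer → target (k1 = 6790 M⁻¹ min⁻¹, Ea1 = 46.0 kJ mol⁻¹)
    crystals ⇌ target, rate k2*(cs2 - [target]) while solid is left; crystals form when [target] > cs2 (cs2 = 14 mM, k2 = 0.457 min⁻¹)
    gas ⇌ reagent, rate k3*(csat - [reagent]) (k3 = 0.241 min⁻¹, csat = 1.1 mM)
    substrate + reagent → isomer of the product (k4 = 32.5 M⁻¹ min⁻¹, Ea4 = 48.0 kJ mol⁻¹)
    substrate ⇌ tautomer (K5 = 1.5, k5 = 0.0107 min⁻¹, Ea5 = 92.0 kJ mol⁻¹, ΔH5 = −38.0 kJ mol⁻¹)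
    (constants at 0 °C)

**The fork.** Gas feeds reagent. Substrate either meets reagent and becomes isomer, or turns into tautomer, which reagent captures as target unless it returns first. We carry the fork ratio (a selectivity factor): target made per isomer made, equal to the tautomer formation constant over the isomer rate per substrate, times the chance of capture. At 0 °C and full reagent this gives 0.299. At fixed temperature the ratio falls as reagent rises, and substrate cancels out of it.

**Birch bracket.** In birch, near zero reagent, the ratio is 313, a ceiling share of 99.7%; at saturation the share is 23.0%. To tighten this, note that tautomer formation at the charge takes 0.332 mM min⁻¹, more than the 0.265 mM min⁻¹ gas delivers at most. So we expect birch reagent near zero until substrate falls to 24.8 mM. At half that level, steady reagent is 0.206 mM and the ratio is 1.59. Taking each half of that substrate at its extreme ratios puts our estimate of isomer between 4.78 mM and 14.3 mM. Our bracket for the birch share is then 53.8% to 84.6%, and we commit to the mean isomer, a share of 69.2%.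

**Warmer flasks.** From coldest to hottest, tautomer formation speeds up 1500 times against 45 for isomer formation, so the cold loss should shrink. The tautomer equilibrium sinks with heat (enthalpy −38.0 kJ mol⁻¹), and capture speeds up 38 times against that 45, so the ceiling should sink too. We bet on oak. At its fastest, supply needs 1.95 h for the charge, less than 3.0 h, so larch should match alder.

**The forecast.** It names oak, with alder 92.9%, birch 68% (63% to 73%), oak 97.9% and larch 92.9%: “At 0 °C tautomerisation (0.33 mM/min, falling) becomes limiting.” Its birch value lies inside our bracket, slightly below our own.

**The run.** The highest is oak: alder 92.9%, birch 69.1%, oak 97.9%, larch 92.9%. The birch share stands inside our bracket. A temperature scan puts the peak for this time at 24.9 °C.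

**At rest?** Birch keeps 0.11% of its substrate at the end. Even at the saturation ratio, that remainder can lower the birch share by about 0.051 percentage points. Computed at ten times the time, birch reads 69.1% at 40.0 h. Oak reads 97.9% and larch 92.9% then, the shares they show at the asked time. Larch held 0% substrate at its change of temperature.

**Neighbour.** With 53 mM of substrate on larch's schedule, gas delivers at most 47.7 mM before cooling, so at least 5.30 mM is still unconverted at the change. Taking the hot part at alder's share and the cold part at the saturation ratio gives a low estimate near 85.9%. The computed share is 88.5%, with 1.2% of the substrate left.

The rate constants stand for no real mixture; the rest is arithmetic.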